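**Plan**
1. Cuts: C11=C12 and C11'=C12' (two Wittig olefinations) give the C15 phosphonium salt of ring A, the C10 trienedial and the C15 phosphonium salt of ring B; in the ring A piece, C8–C9 (acetylide + enone) and C5–CH3 (cross-coupling) are cut next.
2. Ring A is then cut at C4–C5 and C5–C6: it comes from a cyclopentene made of C1, C2, C3, C4 and C6 by insertion of C5 as dibromocarbene and electrocyclic opening of the bicyclo[3.1.0]hexane to the six-membered ring.
3. What makes this possible: in ring A, C4 is a carbinol carbon that is allylic to C5=C6 and next to the carbinol carbon C3. The C4–C5–C6 allyl cation set free by the ring expansion can therefore be caught at C4 by a carbamate oxygen hung on O3. This gives a temporary cis-fused dioxolanone ring (cleaved in step 10) and leaves a bromine on C5 (exchanged for CH3 in step 7).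
4. Forward order: cyclopentenone → (S)-cyclopentenol → dibromocyclopropane → six-membered ring A → methyl group, side chain, phosphonium salt. Ring B is taken from (R)-α-ionone (chain extension, oxidation at C3', reduction, salt). Ring B salt + C10 dialdehyde → C25 aldehyde; + ring A salt → C40 chain.
5. Stereochemistry: C3 by catalyst-controlled reduction of the cyclopentenone, C4 from C3 through the tether, C6' from (R)-α-ionone, C3' by catalyst-controlled reduction, C7=C8 by trans-hydroalumination, the other double bonds by olefination and equilibration to all-E.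

Key step: step 6

Assumption: (R)-α-ionone is bought in high enantiomeric purity; locants C1–C15 and primed locants are carotenoid locants.

**Fragment A (ring A, steps 1–12)**

Step 1
Reactants: 1 3-ethoxycyclopent-2-en-1-one
Product: 3 3-ethoxy-5,5-dimethylcyclopent-2-en-1-one, via monomethyl enone 2 (not isolated)
Conditions: LiN(i-Pr)2 (1.05 equiv), THF, −78 °C; CH3I; then LiN(i-Pr)2 (1.1 equiv), −78 °C; CH3I, −78 °C → rt
Reagents that add atoms: iodomethane, CI
Why: Kinetic α'-deprotonation of the vinylogous ester and SN2 methylation, run twice (Stork–Danheiser-type α'-alkylation), should build the quaternary carbon that becomes C1 with its two methyl groups next to the carbonyl.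

Step 2
Reactants: 3 3-ethoxy-5,5-dimethylcyclopent-2-en-1-one; 4 ethynyltri(propan-2-yl)silane
Product: 6 4,4-dimethyl-3-{[tri(propan-2-yl)silyl]ethynyl}cyclopent-2-en-1-one, via tertiary alcohol 5 (not isolated)
Conditions: 4, n-BuLi, THF, −78 °C; add 3, −78 → 0 °C; then 1 M HCl, THF, rt
Reagents that add atoms: water, O
Why: Stork–Danheiser transposition: the acetylide adds 1,2 to the vinylogous-ester carbonyl, and acid hydrolysis of the enol ether with loss of the tertiary hydroxyl gives the transposed enone, which places the alkyne (future C7–C8) on the carbon next to the gem-dimethyl carbon.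

Step 3
Reactants: 6 4,4-dimethyl-3-{[tri(propan-2-yl)silyl]ethynyl}cyclopent-2-en-1-one
Product: 7 (1S)-4,4-dimethyl-3-{[tri(propan-2-yl)silyl]ethynyl}cyclopent-2-en-1-ol
Conditions: (R)-1-methyl-3,3-diphenyltetrahydro-1H,3H-pyrrolo[1,2-c][1,3,2]oxazaborole (20 mol %), catecholborane, toluene, −78 °C; aq. NaOH work-up
Reagents that add atoms: none
Why: Corey–Bakshi–Shibata reduction, in which the (R)-oxazaborolidine binds the ketone with the conjugated alkenyl flank as the large group and delivers hydride to one face, should give the (S)-allylic alcohol whose carbinol carbon becomes C3.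

Step 4
Reactants: 7 (1S)-4,4-dimethyl-3-{[tri(propan-2-yl)silyl]ethynyl}cyclopent-2-en-1-ol
Product: 8 (1S)-4,4-dimethyl-3-{[tri(propan-2-yl)silyl]ethynyl}cyclopent-2-en-1-yl dimethylcarbamate
Conditions: NaH, THF, 0 °C; (CH3)2NCOCl, 0 °C → rt
Reagents that add atoms: dimethylcarbamoyl chloride, CN(C)C(Cl)=O
Why: O-acylation of the sodium alkoxide by the carbamoyl chloride (carbamate formation) installs a base-stable group whose carbonyl oxygen can later act as an internal nucleophile.

Step 5
Reactants: 8 (1S)-4,4-dimethyl-3-{[tri(propan-2-yl)silyl]ethynyl}cyclopent-2-en-1-yl dimethylcarbamate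
Product: 9 (1S,2S,5R)-6,6-dibromo-4,4-dimethyl-5-{[tri(propan-2-yl)silyl]ethynyl}bicyclo[3.1.0]hexan-2-yl dimethylcarbamate
Conditions: CHBr3, 50% aq. NaOH, benzyltriethylammonium chloride (cat.), CH2Cl2, 0 °C; crude product used cold
Reagents that add atoms: bromoform, BrC(Br)Br
Why: Phase-transfer generation of dibromocarbene and its [2+1] cycloaddition to the trisubstituted ring alkene (the hindered silylalkyne and the carbamate are left) should give the gem-dibromocyclopropane, expected mainly anti to the carbamate; the configuration of the two ring-fusion carbons is erased in step 6.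

Step 6
Reactants: 9 (1S,2S,5R)-6,6-dibromo-4,4-dimethyl-5-{[tri(propan-2-yl)silyl]ethynyl}bicyclo[3.1.0]hexan-2-yl dimethylcarbamate
Product: 12 (3aS,7aS)-7-bromo-5,5-dimethyl-6-{[tri(propan-2-yl)silyl]ethynyl}-3a,4,5,7a-tetrahydro-1,3-benzodioxol-2-one, via allyl cation 10 (not isolated), via dioxolanylium salt 11 (not isolated)
Conditions: AgBF4 (1.2 equiv), CH2Cl2, 0 °C → rt, dark; then 0.5 M aq. HCl–THF, 0 °C
Reagents that add atoms: water, O
Why: Proposed new method: monovalent silver pulls off the bromide that lies over the five-membered ring of 9, the C4–C6 cyclopropane bond opens in a disrotatory two-electron electrocyclic process, and the five-membered ring C1–C2–C3–C4–C6 becomes the six-membered 2-bromocyclohexenyl cation 10 with C5 inserted between C4 and C6 (ring expansion by one atom). The carbamate carbonyl oxygen on O3 then adds to the cation terminus C4 in a 5-exo closure to the cis-fused 2-(dimethylamino)-1,3-dioxolan-2-ylium salt 11, and aqueous acid exchanges the dimethylamino group for oxygen to leave carbonate 12. The closest known reaction types are the silver-promoted electrocyclic ring opening of ring-fused gem-dibromocyclopropanes with capture of the allyl cation by a tethered nucleophile, and carbamate or acyloxy neighbouring-group capture of cationic carbon as in halocyclisation to cyclic carbonates and in the Woodward cis-hydroxylation; their combination is the untested part and is reasonable because no other nucleophile is present and a five-membered ring can form only at C4. The one new stereocentre, C4, is controlled by the tether: the three-atom bridge from C3 reaches the planar cation only on the face that carries O3, so O3 and O4 end up cis, which is 3S,4R in the target. The step needs capture at C4 and not at C6 or the alkyne terminus, which is secured by ring size (five against seven atoms), by the quaternary C1 beside C6 and by the bulky silyl cap; it needs no control of the cyclopropane configuration, since both diastereomers of 9 and any allylic bromide formed by early opening give the same cation 10. The bromine left on C5 is the handle for the C5 methyl group.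

Step 7
Reactants: 12 (3aS,7aS)-7-bromo-5,5-dimethyl-6-{[tri(propan-2-yl)silyl]ethynyl}-3a,4,5,7a-tetrahydro-1,3-benzodioxol-2-one
Product: 13 (3aS,7aR)-5,5,7-trimethyl-6-{[tri(propan-2-yl)silyl]ethynyl}-3a,4,5,7a-tetrahydro-1,3-benzodioxol-2-one
Conditions: CH3ZnCl (2 equiv), Pd[P(t-Bu)3]2 (5 mol %), THF, rt
Reagents that add atoms: methylzinc chloride, C[Zn]Cl
Why: Negishi cross-coupling: zerovalent palladium with the bulky electron-rich phosphine should insert into the C5–Br bond far faster than it can coordinate to the tetrasubstituted alkene to ionise the allylic carbonate, and methyl transfer from zinc with reductive elimination gives the C5 methyl group.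

Step 8
Reactants: 13 (3aS,7aR)-5,5,7-trimethyl-6-{[tri(propan-2-yl)silyl]ethynyl}-3a,4,5,7a-tetrahydro-1,3-benzodioxol-2-one
Product: 14 (3aS,7aR)-6-ethynyl-5,5,7-trimethyl-3a,4,5,7a-tetrahydro-1,3-benzodioxol-2-one
Conditions: (n-Bu)4NF, AcOH, THF, 0 °C → rt
Reagents that add atoms: none
Why: Fluoride-mediated protodesilylation of the alkynylsilane, buffered with acetic acid so that the cyclic carbonate is not attacked, should free the terminal alkyne.

Step 9
Reactants: 14 (3aS,7aR)-6-ethynyl-5,5,7-trimethyl-3a,4,5,7a-tetrahydro-1,3-benzodioxol-2-one; 15 but-3-en-2-one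
Product: 16 (3aS,7aR)-6-(3-hydroxy-3-methylpent-4-en-1-yn-1-yl)-5,5,7-trimethyl-3a,4,5,7a-tetrahydro-1,3-benzodioxol-2-one
Conditions: LiN(i-Pr)2 (1.05 equiv), THF, −78 °C; 15, −78 °C; AcOH quench at −78 °C
Reagents that add atoms: none
Why: Deprotonation of the terminal alkyne by the non-nucleophilic amide base and 1,2-addition of the lithium acetylide to the enone carbonyl (acetylide addition to a ketone), at a temperature where the carbonate is not attacked, should form the C8–C9 bond; both configurations at C9 are expected and both are used.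

Step 10
Reactants: 16 (3aS,7aR)-6-(3-hydroxy-3-methylpent-4-en-1-yn-1-yl)-5,5,7-trimethyl-3a,4,5,7a-tetrahydro-1,3-benzodioxol-2-one
Product: 17 (1S,2R)-4-[(1E)-3-hydroxy-3-methylpenta-1,4-dien-1-yl]-3,5,5-trimethylcyclohex-3-ene-1,2-diol
Conditions: NaAlH2(OCH2CH2OCH3)2 (excess), THF, 0 °C → rt; aq. potassium sodium tartrate
Reagents that add atoms: none
Why: Hydroxyl-directed trans-hydroalumination of the propargylic alcohol should give the 7E alkene after protonolysis, and the same hydride reductively cleaves the cyclic carbonate (the temporary ring) to the cis diol without touching C3 or C4.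

Step 11
Reactants: 17 (1S,2R)-4-[(1E)-3-hydroxy-3-methylpenta-1,4-dien-1-yl]-3,5,5-trimethylcyclohex-3-ene-1,2-diol
Product: 18 (1S,2R)-4-[(1E)-3-hydroxy-3-methylpenta-1,4-dien-1-yl]-3,5,5-trimethylcyclohex-3-ene-1,2-diyl diacetate
Conditions: Ac2O, pyridine, CH2Cl2, 0 °C → rt
Reagents that add atoms: acetic anhydride, CC(=O)OC(C)=O
Why: Acetylation with acetic anhydride/pyridine should esterify the two secondary hydroxyls but not the tertiary one (steric chemoselectivity), so that the allylic C4 oxygen is deactivated towards ionisation in the next step.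

Step 12
Reactants: 18 (1S,2R)-4-[(1E)-3-hydroxy-3-methylpenta-1,4-dien-1-yl]-3,5,5-trimethylcyclohex-3-ene-1,2-diyl diacetate
Product: 19 {(2E,4E)-5-[(3R,4S)-3,4-bis(acetyloxy)-2,6,6-trimethylcyclohex-1-en-1-yl]-3-methylpenta-2,4-dien-1-yl}triphenylphosphonium bromide
Conditions: PPh3·HBr (1.05 equiv), CH2Cl2, 0 °C → rt; trituration with EtOAc
Reagents that add atoms: triphenylphosphine hydrobromide, Br.c1ccc(cc1)P(c1ccccc1)c1ccccc1
Why: Acid-mediated ionisation of the tertiary doubly allylic carbinol to a delocalised cation and attack of triphenylphosphine at the unhindered terminus C11 (allylic transposition, the usual way from vinyl carbinols to C15 phosphonium salts) should give the salt, mainly as the 9E isomer.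

**Fragment B (ring B, steps 13–17)**

Step 13
Reactants: 20 (3E)-4-[(1R)-2,6,6-trimethylcyclohex-2-en-1-yl]but-3-en-2-one; 21 trimethyl phosphonoacetate
Product: 22 methyl (2E,4E)-3-methyl-5-[(1R)-2,6,6-trimethylcyclohex-2-en-1-yl]penta-2,4-dienoate
Conditions: 21, NaH, THF, 0 °C; add 20, rt; chromatography to remove the 2Z isomer
Reagents that add atoms: none
Why: Horner–Wadsworth–Emmons olefination of the methyl ketone by the stabilised phosphonate anion should give the trisubstituted 9'E dienoate as the major isomer without touching C6', because no free strong base is present.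

Step 14
Reactants: 22 methyl (2E,4E)-3-methyl-5-[(1R)-2,6,6-trimethylcyclohex-2-en-1-yl]penta-2,4-dienoate
Product: 23 methyl (2E,4E)-3-methyl-5-[(1R)-2,6,6-trimethyl-4-oxocyclohex-2-en-1-yl]penta-2,4-dienoate
Conditions: t-BuOOH (70% aq.), CrO3 (5 mol %), CH2Cl2, rt
Reagents that add atoms: tert-butyl hydroperoxide, CC(C)(C)OO
Why: Chromium-catalysed allylic oxidation with the hydroperoxide should convert the only ring allylic methylene (C3') into the enone carbonyl, while the hindered doubly allylic C6'–H and the electron-poor dienoate are expected to be left, so C6' keeps its configuration.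

Step 15
Reactants: 23 methyl (2E,4E)-3-methyl-5-[(1R)-2,6,6-trimethyl-4-oxocyclohex-2-en-1-yl]penta-2,4-dienoate
Product: 24 methyl (2E,4E)-5-[(1R,4S)-4-hydroxy-2,6,6-trimethylcyclohex-2-en-1-yl]-3-methylpenta-2,4-dienoate
Conditions: (R)-1-methyl-3,3-diphenyltetrahydro-1H,3H-pyrrolo[1,2-c][1,3,2]oxazaborole (50 mol %), catecholborane, toluene, −78 °C; pH 7 work-up; chromatography
Reagents that add atoms: none
Why: Corey–Bakshi–Shibata reduction of the ring enone with the (R)-oxazaborolidine (alkenyl flank as the large group) should give the 3'S alcohol, cis to the C6' side chain, under reagent control, and any 3'R epimer is a diastereomer that is removed by chromatography.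

Step 16
Reactants: 24 methyl (2E,4E)-5-[(1R,4S)-4-hydroxy-2,6,6-trimethylcyclohex-2-en-1-yl]-3-methylpenta-2,4-dienoate
Product: 25 (2E,4E)-5-[(1R,4S)-4-hydroxy-2,6,6-trimethylcyclohex-2-en-1-yl]-3-methylpenta-2,4-dien-1-ol
Conditions: i-Bu2AlH (3.5 equiv), CH2Cl2, −78 °C; aq. potassium sodium tartrate
Reagents that add atoms: none
Why: 1,2-Reduction of the conjugated ester by the aluminium hydride should give the primary dienylic alcohol without affecting the stereocentres.

Step 17
Reactants: 25 (2E,4E)-5-[(1R,4S)-4-hydroxy-2,6,6-trimethylcyclohex-2-en-1-yl]-3-methylpenta-2,4-dien-1-ol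
Product: 26 {(2E,4E)-5-[(1R,4S)-4-hydroxy-2,6,6-trimethylcyclohex-2-en-1-yl]-3-methylpenta-2,4-dien-1-yl}triphenylphosphonium bromide
Conditions: PPh3·HBr (1.0 equiv), CH2Cl2, 0 °C
Reagents that add atoms: triphenylphosphine hydrobromide, Br.c1ccc(cc1)P(c1ccccc1)c1ccccc1
Why: Ionisation of the primary dienylic alcohol to a pentadienyl cation and capture by triphenylphosphine (allylic phosphonium salt formation) is expected to be much faster at 0 °C than ionisation of the isolated ring allylic alcohol at C3', which is therefore kept with its configuration.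

**Assembly (steps 18–19)**

Step 18
Reactants: 26 {(2E,4E)-5-[(1R,4S)-4-hydroxy-2,6,6-trimethylcyclohex-2-en-1-yl]-3-methylpenta-2,4-dien-1-yl}triphenylphosphonium bromide; 27 (2E,4E,6E)-2,7-dimethylocta-2,4,6-trienedial
Product: 28 (2E,4E,6E,8E,10E,12E)-13-[(1R,4S)-4-hydroxy-2,6,6-trimethylcyclohex-2-en-1-yl]-2,7,11-trimethyltrideca-2,4,6,8,10,12-hexaenal
Conditions: 27 (2.5 equiv), NaOCH3 (1.1 equiv), CH3OH–CH2Cl2, 0 °C → rt, slow addition of 26; then I2 (cat.), CH2Cl2, rt; chromatography
Reagents that add atoms: none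
Why: Wittig olefination of the ylide from 26 with an excess of the symmetrical dialdehyde should form C11'=C12' on one aldehyde group only, and iodine-catalysed equilibration converts the Z isomer at the new double bond into the E isomer.

Step 19
Reactants: 19 {(2E,4E)-5-[(3R,4S)-3,4-bis(acetyloxy)-2,6,6-trimethylcyclohex-1-en-1-yl]-3-methylpenta-2,4-dien-1-yl}triphenylphosphonium bromide; 28 (2E,4E,6E,8E,10E,12E)-13-[(1R,4S)-4-hydroxy-2,6,6-trimethylcyclohex-2-en-1-yl]-2,7,11-trimethyltrideca-2,4,6,8,10,12-hexaenal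
Product: 30 (3S,4R,3'S,6'R)-β,ε-carotene-3,4,3'-triol, via diacetate 29 (not isolated)
Conditions: NaOCH3 (1.2 equiv), CH3OH–CH2Cl2, 0 °C → rt; then more NaOCH3, rt; then reflux in EtOH under Ar; crystallisation
Reagents that add atoms: none
Why: Wittig olefination of the ylide from 19 with aldehyde 28 should form C11=C12 and complete the C40 chain, methoxide then removes the two acetates by transesterification, and heating equilibrates the new double bond to E so that the all-E triol crystallises; no stereocentre is touched.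

**Compound list**
1 | 3-ethoxycyclopent-2-en-1-one | CCOC1=CC(=O)CC1 | starting material
2 | 3-ethoxy-5-methylcyclopent-2-en-1-one (racemic) | CCOC1=CC(=O)C(C)C1 | intermediate
3 | 3-ethoxy-5,5-dimethylcyclopent-2-en-1-one | CCOC1=CC(=O)C(C)(C)C1 | intermediate
4 | ethynyltri(propan-2-yl)silane | C#C[Si](C(C)C)(C(C)C)C(C)C | starting material
5 | 3-ethoxy-5,5-dimethyl-1-{[tri(propan-2-yl)silyl]ethynyl}cyclopent-2-en-1-ol (racemic; present as its lithium alkoxide) | CCOC1=CC(O)(C#C[Si](C(C)C)(C(C)C)C(C)C)C(C)(C)C1 | intermediate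
6 | 4,4-dimethyl-3-{[tri(propan-2-yl)silyl]ethynyl}cyclopent-2-en-1-one | O=C1C=C(C#C[Si](C(C)C)(C(C)C)C(C)C)C(C)(C)C1 | intermediate
7 | (1S)-4,4-dimethyl-3-{[tri(propan-2-yl)silyl]ethynyl}cyclopent-2-en-1-ol | O[C@@H]1C=C(C#C[Si](C(C)C)(C(C)C)C(C)C)C(C)(C)C1 | intermediate
8 | (1S)-4,4-dimethyl-3-{[tri(propan-2-yl)silyl]ethynyl}cyclopent-2-en-1-yl dimethylcarbamate | CN(C)C(=O)O[C@@H]1C=C(C#C[Si](C(C)C)(C(C)C)C(C)C)C(C)(C)C1 | intermediate
9 | (1S,2S,5R)-6,6-dibromo-4,4-dimethyl-5-{[tri(propan-2-yl)silyl]ethynyl}bicyclo[3.1.0]hexan-2-yl dimethylcarbamate (CBr2 bridge anti to the carbamate; the syn isomer reacts alike) | CN(C)C(=O)O[C@H]1CC(C)(C)[C@@]2(C#C[Si](C(C)C)(C(C)C)C(C)C)[C@@H]1C2(Br)Br | intermediate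
10 | 2-bromo-6-[(dimethylcarbamoyl)oxy]-4,4-dimethyl-3-{[tri(propan-2-yl)silyl]ethynyl}cyclohex-2-en-1-ylium tetrafluoroborate (C3 configuration of the target retained) | BrC1=C(C#C[Si](C(C)C)(C(C)C)C(C)C)C(C)(C)C[C@H](OC(=O)N(C)C)[CH+]1.F[B-](F)(F)F | intermediate
11 | (3aS,7aS)-7-bromo-N,N,5,5-tetramethyl-6-{[tri(propan-2-yl)silyl]ethynyl}-3a,4,5,7a-tetrahydro-1,3-benzodioxol-2-iminium tetrafluoroborate | BrC1=C(C#C[Si](C(C)C)(C(C)C)C(C)C)C(C)(C)C[C@@H]2OC(=[N+](C)C)O[C@H]12.F[B-](F)(F)F | intermediate
12 | (3aS,7aS)-7-bromo-5,5-dimethyl-6-{[tri(propan-2-yl)silyl]ethynyl}-3a,4,5,7a-tetrahydro-1,3-benzodioxol-2-one | BrC1=C(C#C[Si](C(C)C)(C(C)C)C(C)C)C(C)(C)C[C@@H]2OC(=O)O[C@H]12 | intermediate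
13 | (3aS,7aR)-5,5,7-trimethyl-6-{[tri(propan-2-yl)silyl]ethynyl}-3a,4,5,7a-tetrahydro-1,3-benzodioxol-2-one | CC1=C(C#C[Si](C(C)C)(C(C)C)C(C)C)C(C)(C)C[C@@H]2OC(=O)O[C@H]12 | intermediate
14 | (3aS,7aR)-6-ethynyl-5,5,7-trimethyl-3a,4,5,7a-tetrahydro-1,3-benzodioxol-2-one | CC1=C(C#C)C(C)(C)C[C@@H]2OC(=O)O[C@H]12 | intermediate
15 | but-3-en-2-one | CC(=O)C=C | starting material
16 | (3aS,7aR)-6-(3-hydroxy-3-methylpent-4-en-1-yn-1-yl)-5,5,7-trimethyl-3a,4,5,7a-tetrahydro-1,3-benzodioxol-2-one (both configurations at the new carbinol carbon) | CC1=C(C#CC(C)(O)C=C)C(C)(C)C[C@@H]2OC(=O)O[C@H]12 | intermediate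
17 | (1S,2R)-4-[(1E)-3-hydroxy-3-methylpenta-1,4-dien-1-yl]-3,5,5-trimethylcyclohex-3-ene-1,2-diol (both C9 epimers) | C=CC(C)(O)/C=C/C1=C(C)[C@@H](O)[C@@H](O)CC1(C)C | intermediate
18 | (1S,2R)-4-[(1E)-3-hydroxy-3-methylpenta-1,4-dien-1-yl]-3,5,5-trimethylcyclohex-3-ene-1,2-diyl diacetate (both C9 epimers) | C=CC(C)(O)/C=C/C1=C(C)[C@@H](OC(C)=O)[C@@H](OC(C)=O)CC1(C)C | intermediate
19 | {(2E,4E)-5-[(3R,4S)-3,4-bis(acetyloxy)-2,6,6-trimethylcyclohex-1-en-1-yl]-3-methylpenta-2,4-dien-1-yl}triphenylphosphonium bromide | [Br-].c1ccccc1[P+](c1ccccc1)(c1ccccc1)C/C=C(C)/C=C/C1=C(C)[C@@H](OC(C)=O)[C@@H](OC(C)=O)CC1(C)C | intermediate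
20 | (3E)-4-[(1R)-2,6,6-trimethylcyclohex-2-en-1-yl]but-3-en-2-one, (R)-α-ionone | CC1=CCCC(C)(C)[C@H]1/C=C/C(C)=O | starting material
21 | trimethyl phosphonoacetate | COC(=O)CP(=O)(OC)OC | starting material
22 | methyl (2E,4E)-3-methyl-5-[(1R)-2,6,6-trimethylcyclohex-2-en-1-yl]penta-2,4-dienoate | CC1=CCCC(C)(C)[C@H]1/C=C/C(C)=C/C(=O)OC | intermediate
23 | methyl (2E,4E)-3-methyl-5-[(1R)-2,6,6-trimethyl-4-oxocyclohex-2-en-1-yl]penta-2,4-dienoate | CC1=CC(=O)CC(C)(C)[C@H]1/C=C/C(C)=C/C(=O)OC | intermediate
24 | methyl (2E,4E)-5-[(1R,4S)-4-hydroxy-2,6,6-trimethylcyclohex-2-en-1-yl]-3-methylpenta-2,4-dienoate | CC1=C[C@@H](O)CC(C)(C)[C@H]1/C=C/C(C)=C/C(=O)OC | intermediate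
25 | (2E,4E)-5-[(1R,4S)-4-hydroxy-2,6,6-trimethylcyclohex-2-en-1-yl]-3-methylpenta-2,4-dien-1-ol | CC1=C[C@@H](O)CC(C)(C)[C@H]1/C=C/C(C)=C/CO | intermediate
26 | {(2E,4E)-5-[(1R,4S)-4-hydroxy-2,6,6-trimethylcyclohex-2-en-1-yl]-3-methylpenta-2,4-dien-1-yl}triphenylphosphonium bromide | CC1=C[C@@H](O)CC(C)(C)[C@H]1/C=C/C(C)=C/C[P+](c1ccccc1)(c1ccccc1)c1ccccc1.[Br-] | intermediate
27 | (2E,4E,6E)-2,7-dimethylocta-2,4,6-trienedial | O=C/C(C)=C/C=C/C=C(C)/C=O | starting material
28 | (2E,4E,6E,8E,10E,12E)-13-[(1R,4S)-4-hydroxy-2,6,6-trimethylcyclohex-2-en-1-yl]-2,7,11-trimethyltrideca-2,4,6,8,10,12-hexaenal | CC1=C[C@@H](O)CC(C)(C)[C@H]1/C=C/C(C)=C/C=C/C(C)=C/C=C/C=C(C)/C=O | intermediate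
29 | (3S,4R,3'S,6'R)-β,ε-carotene-3,4,3'-triol 3,4-diacetate | CC1=C[C@@H](O)CC(C)(C)[C@H]1/C=C/C(C)=C/C=C/C(C)=C/C=C/C=C(C)/C=C/C=C(C)/C=C/C1=C(C)[C@@H](OC(C)=O)[C@@H](OC(C)=O)CC1(C)C | intermediate
30 | (3S,4R,3'S,6'R)-β,ε-carotene-3,4,3'-triol (all-E) | CC1=C[C@@H](O)CC(C)(C)[C@H]1/C=C/C(C)=C/C=C/C(C)=C/C=C/C=C(C)/C=C/C=C(C)/C=C/C1=C(C)[C@@H](O)[C@@H](O)CC1(C)C | target

**Step count and risks**
Total steps: 19. Longest linear sequence: 13 steps (steps 1–12, then step 19).

Steps most likely to fail:

1. Step 6. The allyl cation may be captured from outside, lose a proton, or the iminium salt may open to a hydroxy carbamate instead of closing to the carbonate, so that C4 forms without control. The fallback uses known chemistry and sets C4 by oxidation and hydride reduction instead of by the tether. It sets out from 7: silylation with t-BuMe2SiCl/imidazole gives the silyl ether F1. Dibromocarbene addition as in step 5 gives the dibromocyclopropane F2. AgBF4 in aqueous acetone opens F2 with capture of the cation by water at the less hindered C4 to give the bromo allylic alcohol F3 as a mixture of C4 epimers. Dess–Martin oxidation gives the bromo enone F4. LiBH(s-Bu)3 in THF at −78 °C, delivering hydride to the face opposite to the neighbouring silyloxy group, gives the cis alcohol F5. HCl in CH3OH removes the O-silyl group (the alkynylsilane stays) to give the cis diol F6. 1,1'-Carbonyldiimidazole closes the carbonate, and the route is rejoined at 12.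

2. Step 7. Zerovalent palladium may ionise the allylic carbonate (allylpalladium formation, loss of CO2, methyl transfer to C4 or C6), or oxidative addition at the tetrasubstituted bromoalkene may be too slow. In the fallback the allylic leaving group is removed before the coupling and a boron reagent is used. It sets out from 12: K2CO3 in CH3OH cleaves the carbonate to the bromo diol (identical with F6). Suzuki–Miyaura coupling with trimethylboroxine (PdCl2[1,1'-bis(diphenylphosphino)ferrocene], K2CO3, aqueous dioxane) gives the methylated cis diol F7. 1,1'-Carbonyldiimidazole re-forms the carbonate, and the route is rejoined at 13.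

3. Step 3. The catalyst may discriminate poorly between the two flanks of a cyclopentenone that has no α-substituent, which would lower the enantiomeric purity of both stereocentres of ring A. The fallback is resolution instead of asymmetric reduction. It sets out from 6: NaBH4/CeCl3 (Luche reduction) gives the racemic alcohol F8. With vinyl acetate, an immobilised lipase chosen from a panel for the required selectivity acetylates the (R)-enantiomer to the acetate F9 and leaves the (S)-alcohol, which is separated by chromatography; the route is rejoined at 7.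

**Further compounds**
F1 | step 6 | tert-butyl{[(1S)-4,4-dimethyl-3-{[tri(propan-2-yl)silyl]ethynyl}cyclopent-2-en-1-yl]oxy}dimethylsilane | CC(C)(C)[Si](C)(C)O[C@@H]1C=C(C#C[Si](C(C)C)(C(C)C)C(C)C)C(C)(C)C1
F2 | step 6 | tert-butyl{[(1S,2S,5R)-6,6-dibromo-4,4-dimethyl-5-{[tri(propan-2-yl)silyl]ethynyl}bicyclo[3.1.0]hexan-2-yl]oxy}dimethylsilane | CC(C)(C)[Si](C)(C)O[C@H]1CC(C)(C)[C@@]2(C#C[Si](C(C)C)(C(C)C)C(C)C)[C@@H]1C2(Br)Br
F3 | step 6 | (6S)-2-bromo-6-{[tert-butyl(dimethyl)silyl]oxy}-4,4-dimethyl-3-{[tri(propan-2-yl)silyl]ethynyl}cyclohex-2-en-1-ol (both C1 epimers) | BrC1=C(C#C[Si](C(C)C)(C(C)C)C(C)C)C(C)(C)C[C@H](O[Si](C)(C)C(C)(C)C)C1O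
F4 | step 6 | (6S)-2-bromo-6-{[tert-butyl(dimethyl)silyl]oxy}-4,4-dimethyl-3-{[tri(propan-2-yl)silyl]ethynyl}cyclohex-2-en-1-one | BrC1=C(C#C[Si](C(C)C)(C(C)C)C(C)C)C(C)(C)C[C@H](O[Si](C)(C)C(C)(C)C)C1=O
F5 | step 6 | (1S,6S)-2-bromo-6-{[tert-butyl(dimethyl)silyl]oxy}-4,4-dimethyl-3-{[tri(propan-2-yl)silyl]ethynyl}cyclohex-2-en-1-ol | BrC1=C(C#C[Si](C(C)C)(C(C)C)C(C)C)C(C)(C)C[C@H](O[Si](C)(C)C(C)(C)C)[C@@H]1O
F6 | step 6 | (1S,2S)-3-bromo-5,5-dimethyl-4-{[tri(propan-2-yl)silyl]ethynyl}cyclohex-3-ene-1,2-diol | BrC1=C(C#C[Si](C(C)C)(C(C)C)C(C)C)C(C)(C)C[C@H](O)[C@@H]1O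
F7 | step 7 | (1S,2R)-3,5,5-trimethyl-4-{[tri(propan-2-yl)silyl]ethynyl}cyclohex-3-ene-1,2-diol | CC1=C(C#C[Si](C(C)C)(C(C)C)C(C)C)C(C)(C)C[C@H](O)[C@@H]1O
F8 | step 3 | 4,4-dimethyl-3-{[tri(propan-2-yl)silyl]ethynyl}cyclopent-2-en-1-ol (racemic) | OC1C=C(C#C[Si](C(C)C)(C(C)C)C(C)C)C(C)(C)C1
F9 | step 3 | (1R)-4,4-dimethyl-3-{[tri(propan-2-yl)silyl]ethynyl}cyclopent-2-en-1-yl acetate | CC(=O)O[C@H]1C=C(C#C[Si](C(C)C)(C(C)C)C(C)C)C(C)(C)C1
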